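The route rests on cutting the 3-hydroxy-β ring (C1–C6 of the carotenoid skeleton) across C4–C5 and C1–C6. Its tetrasubstituted C5=C6 alkene is treated as a masked alkyne and the C3 oxygen, para to C6, as a masked 2-silyloxydiene: a Lewis-acid-promoted Diels–Alder reaction of the silyl dienol ether of mesityl oxide with ethyl but-2-ynoate forms both ring bonds and places the gem-dimethyl group, the C5 methyl, the C3 oxygen and the C7 carbon in one operation. Enzymatic reduction sets C3; sulfone chemistry extends C7 to a C20 phosphonium salt, joined at the end by a Wittig reaction to a C20 aldehyde carrying the ylidenebutenolide and the ε ring.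

Key step: step 2

Remark: carotenoid numbering is used for ring and chain atoms (primed numbers for the ε/butenolide half), and the ketoreductase of step 3 is assumed to be selected from a commercial enzyme panel for (R)-selectivity on ketone 5.

Step 1
Reactants: 1 mesityl oxide
Product: 2 tert-butyldimethyl[(4-methylpenta-1,3-dien-2-yl)oxy]silane
Conditions: TBSOTf, Et3N, CH2Cl2, 0 °C
Reagents that add atoms: tert-butyldimethylsilyl trifluoromethanesulfonate, CC(C)(C)[Si](C)(C)OS(=O)(=O)C(F)(F)F
Why: Silyl enol ether formation by soft enolisation: O-silylation of the enone and removal of an acetyl-methyl proton by Et3N should give the cross-conjugated 2-silyloxydiene.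

Step 2
Reactants: 2 tert-butyldimethyl[(4-methylpenta-1,3-dien-2-yl)oxy]silane; 3 ethyl but-2-ynoate
Product: 5 ethyl 2,6,6-trimethyl-4-oxocyclohex-1-ene-1-carboxylate, via silyl dienol ether adduct 4 (not isolated)
Conditions: AlBr3 (0.3 equiv), AlMe3 (0.03 equiv), PhMe/CH2Cl2, −10 → 25 °C; then 1 M HCl, THF, 0 °C
Reagents that add atoms: none
Why: Diels–Alder reaction of a 2-silyloxydiene with an acetylenic ester, run under aluminium Lewis-acid activation as a strongly asynchronous [4+2] (in the limit a Mukaiyama–Michael addition followed by ring closure of the allenoate onto the silyloxyallyl cation): the nucleophilic CH2 terminus of 2 bonds to the methyl-bearing β-carbon of the ynoate (C4–C5) and the ester-bearing α-carbon then bonds to the dimethylated diene terminus (C1–C6). The closest known reaction type is the Lewis-acid-promoted cycloaddition of hindered 2-silyloxydienes with conjugated carbonyl dienophiles. The six-membered ring closes in the [4+2] mode (6-endo-trig in the stepwise limit), and because the dienophile is an alkyne the C5=C6 double bond is delivered directly in its final tetrasubstituted position. No stereocentre is created; C3, the only one of this ring, is set in step 3 on the ketone that hydrolysis of the silyl enol ether unveils. The step needs para regioselectivity (silyloxy carbon opposite the ester-bearing carbon), secured by the matched polarisation of the two partners, and six- over four-membered ring closure, favoured because closure at the silyloxy carbon is reversible; cold dilute acid then hydrolyses the enol ether by protonation at C2 without moving the double bond into conjugation with the ketone.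

Step 3
Reactants: 5 ethyl 2,6,6-trimethyl-4-oxocyclohex-1-ene-1-carboxylate
Product: 6 ethyl (4R)-4-hydroxy-2,6,6-trimethylcyclohex-1-ene-1-carboxylate
Conditions: (R)-selective NADPH-dependent ketoreductase, NADP+ (cat.), i-PrOH, phosphate buffer pH 7, 30 °C
Reagents that add atoms: none
Why: Biocatalytic ketone reduction: the enzyme should deliver hydride to a single face of the ring ketone (its pocket distinguishing the CH2–CMe2 flank from the CH2–C(Me)=C flank) and so set C3 as R, while the neutral buffer leaves the C5=C6 double bond in place.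

Step 4
Reactants: 6 ethyl (4R)-4-hydroxy-2,6,6-trimethylcyclohex-1-ene-1-carboxylate
Product: 7 ethyl (4R)-4-[(tert-butyldimethylsilyl)oxy]-2,6,6-trimethylcyclohex-1-ene-1-carboxylate
Conditions: TBSCl, imidazole, DMF, 25 °C
Reagents that add atoms: tert-butyldimethylsilyl chloride, CC(C)(C)[Si](C)(C)Cl
Why: Standard silylation protects the C3 hydroxyl against the organolithium and alkoxide reagents of steps 8–10.

Step 5
Reactants: 7 ethyl (4R)-4-[(tert-butyldimethylsilyl)oxy]-2,6,6-trimethylcyclohex-1-ene-1-carboxylate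
Product: 8 {(4R)-4-[(tert-butyldimethylsilyl)oxy]-2,6,6-trimethylcyclohex-1-en-1-yl}methanol
Conditions: i-Bu2AlH, CH2Cl2, −78 → 0 °C
Reagents that add atoms: none
Why: Hydride reduction of the hindered conjugated ester by i-Bu2AlH should give the primary allylic alcohol and leave the silyl ether untouched.

Step 6
Reactants: 8 {(4R)-4-[(tert-butyldimethylsilyl)oxy]-2,6,6-trimethylcyclohex-1-en-1-yl}methanol
Product: 10 ({(4R)-4-[(tert-butyldimethylsilyl)oxy]-2,6,6-trimethylcyclohex-1-en-1-yl}methylsulfonyl)benzene, via allylic bromide 9 (not isolated)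
Conditions: CBr4, PPh3, CH2Cl2, 0 °C; then PhSO2Na, DMF, 25 °C
Reagents that add atoms: sodium benzenesulfinate, [Na+].[O-]S(=O)c1ccccc1
Why: Appel bromination followed by S-alkylation of the sulfinate (SN2) should give the allylic sulfone, the tetrasubstituted double bond staying in the ring as the more stable isomer.

Step 7
Reactants: 11 geranyl acetate
Product: 12 (2E,6E)-3,7-dimethyl-8-oxoocta-2,6-dien-1-yl acetate
Conditions: SeO2, EtOH (95%), reflux
Reagents that add atoms: selenium dioxide, O=[Se]=O
Why: Riley oxidation attacks the E-methyl group of the more electron-rich terminal trisubstituted alkene (ene reaction then 2,3-sigmatropic shift) and should give the (E)-enal without touching the allylic acetate end.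

Step 8
Reactants: 10 ({(4R)-4-[(tert-butyldimethylsilyl)oxy]-2,6,6-trimethylcyclohex-1-en-1-yl}methylsulfonyl)benzene; 12 (2E,6E)-3,7-dimethyl-8-oxoocta-2,6-dien-1-yl acetate
Product: 14 (2E,6E)-8-hydroxy-3,7-dimethyl-9-(phenylsulfonyl)-9-{(4R)-4-[(tert-butyldimethylsilyl)oxy]-2,6,6-trimethylcyclohex-1-en-1-yl}nona-2,6-dien-1-yl acetate (mixture at the two new centres), via lithiated sulfone 13 (not isolated)
Conditions: n-BuLi, THF, −78 °C; then 12, −78 °C; H2O
Reagents that add atoms: none
Why: The α-sulfonyl carbanion adds to the aldehyde (first stage of a Julia olefination) far faster than to the acetate at −78 °C, forming the C7–C8 bond; the two new stereocentres arise as a mixture that is irrelevant because both are erased in step 10.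

Step 9
Reactants: 14 the β-hydroxy sulfone
Product: 15 (2E,6E)-8-(methoxymethoxy)-3,7-dimethyl-9-(phenylsulfonyl)-9-{(4R)-4-[(tert-butyldimethylsilyl)oxy]-2,6,6-trimethylcyclohex-1-en-1-yl}nona-2,6-dien-1-yl acetate
Conditions: MOMCl, i-Pr2NEt, CH2Cl2, 0 → 25 °C
Reagents that add atoms: chloromethyl methyl ether, COCCl
Why: Acetal formation turns the hindered secondary hydroxyl into an alkoxy leaving group suited to base-induced elimination and blocks retro-aldol cleavage.

Step 10
Reactants: 15 the β-(methoxymethoxy) sulfone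
Product: 17 (3R)-3-[(tert-butyldimethylsilyl)oxy]retinol (all-E), via dienyl sulfone 16 (not isolated)
Conditions: KOMe, cyclohexane, 40 °C
Reagents that add atoms: none
Why: Sulfone double elimination: methoxide removes the acidic C7–H and expels the alkoxy group (E1cB) to the dienyl sulfone, which isomerises to the allylic sulfone and loses sulfinate by 1,6-elimination, so that C7=C8 and C11=C12 are created under conditions that should favour the all-E tetraene, the acetate being cleaved by methoxide in the same pot.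

Step 11
Reactants: 17 (3R)-3-[(tert-butyldimethylsilyl)oxy]retinol
Product: 18 [(3R)-3-hydroxyretinyl]triphenylphosphonium bromide (all-E)
Conditions: PPh3·HBr (1.5 equiv), MeOH, 25 °C
Reagents that add atoms: triphenylphosphine hydrobromide, Br.c1ccccc1P(c1ccccc1)c1ccccc1
Why: Acid ionises the allylic alcohol to the delocalised pentaenyl cation, which PPh3 captures at the terminal C15 (phosphonium salt formation), and the acidic methanol should at the same time cleave the silyl ether by solvolysis.

Step 12
Reactants: 19 isobutyraldehyde; 20 ethyl vinyl ketone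
Product: 22 2,4,4-trimethylcyclohex-2-en-1-one, via Michael adduct 21 (not isolated)
Conditions: H2SO4 (cat.), PhH, 45 °C → reflux, removal of water
Reagents that add atoms: none
Why: Acid-catalysed Robinson annulation: Michael addition of the aldehyde enol to the vinyl ketone followed by intramolecular aldol condensation should give the trimethylcyclohexenone.

Step 13
Reactants: 22 2,4,4-trimethylcyclohex-2-en-1-one
Product: 23 (1S)-2,4,4-trimethylcyclohex-2-en-1-ol
Conditions: (R)-2-methyl-CBS-oxazaborolidine (cat.), BH3·SMe2, THF, −20 °C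
Reagents that add atoms: none
Why: CBS reduction: in the catalyst–borane–ketone complex the α-methylalkenyl branch acts as the large group, so the (R)-oxazaborolidine should deliver hydride to the face that gives the (S)-allylic alcohol.

Step 14
Reactants: 23 (1S)-2,4,4-trimethylcyclohex-2-en-1-ol
Product: 25 ethyl 2-[(1R)-2,6,6-trimethylcyclohex-2-en-1-yl]acetate, via ketene acetal 24 (not isolated)
Conditions: CH3C(OEt)3, EtCO2H (cat.), xylene, 140 °C, distilling off EtOH
Reagents that add atoms: triethyl orthoacetate, CCOC(C)(OCC)OCC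
Why: Johnson–Claisen rearrangement: the ketene acetal formed by exchange with the orthoester undergoes a suprafacial [3,3] shift in which the new C6'–C7' bond forms on the ring face from which the C–O bond departs, transferring the (S)-carbinol configuration into the (R)-configured C6' next to the gem-dimethyl carbon.

Step 15
Reactants: 25 ethyl 2-[(1R)-2,6,6-trimethylcyclohex-2-en-1-yl]acetate
Product: 26 ethyl 2-[(1R)-2,6,6-trimethyl-4-oxocyclohex-2-en-1-yl]acetate
Conditions: Pd(OH)2/C (cat.), t-BuOOH, K2CO3, CH2Cl2, 0 → 25 °C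
Reagents that add atoms: tert-butyl hydroperoxide, CC(C)(C)OO
Why: Palladium-catalysed allylic oxidation with t-BuOOH should convert the only allylic ring methylene (C3') into the enone, the hindered tertiary C6'–H and the vinylic methyl group reacting more slowly.

Step 16
Reactants: 26 ethyl 2-[(1R)-2,6,6-trimethyl-4-oxocyclohex-2-en-1-yl]acetate
Product: 27 ethyl 2-[(1R,4R)-4-hydroxy-2,6,6-trimethylcyclohex-2-en-1-yl]acetate
Conditions: (S)-2-methyl-CBS-oxazaborolidine (cat.), catecholborane, PhMe, −78 °C
Reagents that add atoms: none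
Why: CBS reduction with catecholborane (1,2-selective for enones): the (S)-oxazaborolidine, with the alkenyl branch as large group, should give the (3'R)-alcohol, and the substrate reinforces this because its axial C1' methyl group shields the opposite face, so the hydroxyl ends up trans to the C6' side chain.

Step 17
Reactants: 27 ethyl 2-[(1R,4R)-4-hydroxy-2,6,6-trimethylcyclohex-2-en-1-yl]acetate
Product: 28 ethyl 2-{(1R,4R)-4-[(tert-butyldimethylsilyl)oxy]-2,6,6-trimethylcyclohex-2-en-1-yl}acetate
Conditions: TBSCl, imidazole, DMF, 25 °C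
Reagents that add atoms: tert-butyldimethylsilyl chloride, CC(C)(C)[Si](C)(C)Cl
Why: Silylation protects the allylic alcohol for the Grignard and oxidation steps.

Step 18
Reactants: 28 the silyl ether ester
Product: 29 2-{(1R,4R)-4-[(tert-butyldimethylsilyl)oxy]-2,6,6-trimethylcyclohex-2-en-1-yl}ethan-1-ol
Conditions: LiAlH4, Et2O, 0 °C
Reagents that add atoms: none
Why: LiAlH4 reduces the ester to the primary alcohol without affecting the silyl ether or the ring alkene.

Step 19
Reactants: 29 the primary alcohol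
Product: 30 {[(1R,4R)-4-(2-bromoethyl)-3,5,5-trimethylcyclohex-2-en-1-yl]oxy}(tert-butyl)dimethylsilane
Conditions: CBr4, PPh3, CH2Cl2, 0 °C
Reagents that add atoms: carbon tetrabromide, BrC(Br)(Br)Br
Why: The Appel reaction converts the primary alcohol into the bromide under neutral conditions tolerated by the allylic silyl ether.

Step 20
Reactants: 30 the primary bromide; 31 prop-2-yn-1-ol
Product: 35 (2Z)-2-(2-{(1R,4R)-4-[(tert-butyldimethylsilyl)oxy]-2,6,6-trimethylcyclohex-2-en-1-yl}ethyl)-3-iodoprop-2-en-1-ol, via Grignard reagent 32 (not isolated), via bromomagnesium propargyl alkoxide 33 (not isolated), via alkenylmagnesium chelate 34 (not isolated)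
Conditions: 30, Mg, THF, 25 → 40 °C; 31, EtMgBr, THF, 0 °C; combine, CuI (10 mol%), 0 → 25 °C; then I2, −78 → 0 °C; H2O
Reagents that add atoms: iodine, II
Why: Copper-catalysed anti-carbomagnesiation of the magnesium alkoxide of propargyl alcohol puts the alkyl group on C2 and magnesium on C3 cis to the CH2O group in a five-membered chelate, and iodinolysis of the C–Mg bond with retention should give the (Z)-3-iodo-2-alkylallyl alcohol.

Step 21
Reactants: 35 the (Z)-iodo allylic alcohol
Product: 37 (2Z)-2-(2-{(1R,4R)-4-[(tert-butyldimethylsilyl)oxy]-2,6,6-trimethylcyclohex-2-en-1-yl}ethyl)-3-iodoprop-2-enoic acid, via iodoenal 36 (not isolated)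
Conditions: TEMPO (cat.), PhI(OAc)2, MeCN/H2O, 25 °C
Reagents that add atoms: water, O
Why: TEMPO-catalysed oxidation with PhI(OAc)2 in aqueous acetonitrile takes the primary allylic alcohol through the enal and its hydrate to the acid without isomerising the (Z)-iodoalkene or touching the silyl ether.

Step 22
Reactants: 37 the (Z)-iodo acid; 38 (E)-3-methylpent-2-en-4-yn-1-ol
Product: 40 (5Z)-3-(2-{(1R,4R)-4-[(tert-butyldimethylsilyl)oxy]-2,6,6-trimethylcyclohex-2-en-1-yl}ethyl)-5-[(2E)-4-hydroxy-2-methylbut-2-en-1-ylidene]furan-2(5H)-one, via enynoic acid 39 (not isolated)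
Conditions: PdCl2(PPh3)2 (5 mol%), CuI (10 mol%), Et3N, MeCN, 25 °C
Reagents that add atoms: none
Why: Sonogashira coupling at the vinyl iodide followed in situ by 5-exo-dig anti-addition of the carboxylate across the metal-activated alkyne should give the (Z)-γ-ylidenebutenolide, the E geometry of the enynol being retained.

Step 23
Reactants: 40 the butenolide alcohol
Product: 41 (2E)-4-[(2Z)-4-(2-{(1R,4R)-4-[(tert-butyldimethylsilyl)oxy]-2,6,6-trimethylcyclohex-2-en-1-yl}ethyl)-5-oxofuran-2(5H)-ylidene]-3-methylbut-2-enal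
Conditions: MnO2, CH2Cl2, 25 °C
Reagents that add atoms: none
Why: MnO2 selectively oxidises the primary dienylic alcohol to the conjugated aldehyde.

Step 24
Reactants: 41 the silyl-protected butenolide aldehyde
Product: 42 (2E)-4-[(2Z)-4-{2-[(1R,4R)-4-hydroxy-2,6,6-trimethylcyclohex-2-en-1-yl]ethyl}-5-oxofuran-2(5H)-ylidene]-3-methylbut-2-enal
Conditions: Bu4NF, AcOH, THF, 0 → 25 °C
Reagents that add atoms: none
Why: Fluoride buffered with acetic acid cleaves the allylic silyl ether without ionising the acid-labile allylic C3'–O bond or opening the enol lactone.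

Step 25
Reactants: 18 [(3R)-3-hydroxyretinyl]triphenylphosphonium bromide; 42 the hydroxy butenolide aldehyde
Product: 45 CNP0242041.1 (all-E polyene with Z-ylidenebutenolide and 3R,3'R,6'R configuration), via ylide 43 (not isolated), via 15Z isomer 44 (not isolated)
Conditions: NaN(SiMe3)2 (1.05 equiv), THF, −78 °C; then 42, −78 → 0 °C; then PhH, 40 °C, dark, argon
Reagents that add atoms: none
Why: Wittig reaction of the semi-stabilised polyenyl ylide with the conjugated aldehyde forms the central C15=C15' double bond, and the 15Z isomer formed alongside should equilibrate under mild thermal conditions to the more stable all-E polyene, the three stereocentres and the Z-ylidene lactone being untouched.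

Compound list
1 | mesityl oxide (4-methylpent-3-en-2-one) | CC(=O)C=C(C)C | starting material
2 | tert-butyldimethyl[(4-methylpenta-1,3-dien-2-yl)oxy]silane | C=C(O[Si](C)(C)C(C)(C)C)C=C(C)C | intermediate
3 | ethyl but-2-ynoate | CC#CC(=O)OCC | starting material
4 | ethyl 4-[(tert-butyldimethylsilyl)oxy]-2,6,6-trimethylcyclohexa-1,4-diene-1-carboxylate | CCOC(=O)C1=C(C)CC(O[Si](C)(C)C(C)(C)C)=CC1(C)C | intermediate
5 | ethyl 2,6,6-trimethyl-4-oxocyclohex-1-ene-1-carboxylate | CCOC(=O)C1=C(C)CC(=O)CC1(C)C | intermediate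
6 | ethyl (4R)-4-hydroxy-2,6,6-trimethylcyclohex-1-ene-1-carboxylate | CCOC(=O)C1=C(C)C[C@@H](O)CC1(C)C | intermediate
7 | ethyl (4R)-4-[(tert-butyldimethylsilyl)oxy]-2,6,6-trimethylcyclohex-1-ene-1-carboxylate | CCOC(=O)C1=C(C)C[C@@H](O[Si](C)(C)C(C)(C)C)CC1(C)C | intermediate
8 | {(4R)-4-[(tert-butyldimethylsilyl)oxy]-2,6,6-trimethylcyclohex-1-en-1-yl}methanol | OCC1=C(C)C[C@@H](O[Si](C)(C)C(C)(C)C)CC1(C)C | intermediate
9 | allylic bromide of 8 (4R) | BrCC1=C(C)C[C@@H](O[Si](C)(C)C(C)(C)C)CC1(C)C | intermediate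
10 | ({(4R)-4-[(tert-butyldimethylsilyl)oxy]-2,6,6-trimethylcyclohex-1-en-1-yl}methylsulfonyl)benzene | O=S(=O)(CC1=C(C)C[C@@H](O[Si](C)(C)C(C)(C)C)CC1(C)C)c1ccccc1 | intermediate
11 | geranyl acetate | CC(=O)OC/C=C(\C)CCC=C(C)C | starting material
12 | (2E,6E)-3,7-dimethyl-8-oxoocta-2,6-dien-1-yl acetate | CC(=O)OC/C=C(\C)CC/C=C(\C)C=O | intermediate
13 | α-lithio derivative of sulfone 10 | [Li]C(C1=C(C)C[C@@H](O[Si](C)(C)C(C)(C)C)CC1(C)C)S(=O)(=O)c1ccccc1 | intermediate
14 | β-hydroxy sulfone (C7/C8 mixture) | CC(=O)OC/C=C(\C)CC/C=C(\C)C(O)C(C1=C(C)C[C@@H](O[Si](C)(C)C(C)(C)C)CC1(C)C)S(=O)(=O)c1ccccc1 | intermediate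
15 | β-(methoxymethoxy) sulfone (C7/C8 mixture) | CC(=O)OC/C=C(\C)CC/C=C(\C)C(OCOC)C(C1=C(C)C[C@@H](O[Si](C)(C)C(C)(C)C)CC1(C)C)S(=O)(=O)c1ccccc1 | intermediate
16 | dienyl sulfone (C15 alcohol; C7=C8 geometry undefined) | OC/C=C(\C)CC/C=C(\C)C=C(C1=C(C)C[C@@H](O[Si](C)(C)C(C)(C)C)CC1(C)C)S(=O)(=O)c1ccccc1 | intermediate
17 | (3R)-3-[(tert-butyldimethylsilyl)oxy]retinol (all-E) | OC/C=C(C)/C=C/C=C(C)/C=C/C1=C(C)C[C@@H](O[Si](C)(C)C(C)(C)C)CC1(C)C | intermediate
18 | [(3R)-3-hydroxyretinyl]triphenylphosphonium bromide (all-E) | [Br-].c1ccccc1[P+](c1ccccc1)(c1ccccc1)C/C=C(C)/C=C/C=C(C)/C=C/C1=C(C)C[C@@H](O)CC1(C)C | intermediate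
19 | isobutyraldehyde | CC(C)C=O | starting material
20 | ethyl vinyl ketone (pent-1-en-3-one) | CCC(=O)C=C | starting material
21 | 2,2-dimethyl-5-oxoheptanal | CCC(=O)CCC(C)(C)C=O | intermediate
22 | 2,4,4-trimethylcyclohex-2-en-1-one | CC1=CC(C)(C)CCC1=O | intermediate
23 | (1S)-2,4,4-trimethylcyclohex-2-en-1-ol | CC1=CC(C)(C)CC[C@@H]1O | intermediate
24 | (1S)-1-[(1-ethoxyvinyl)oxy]-2,4,4-trimethylcyclohex-2-ene | CC1=CC(C)(C)CC[C@@H]1OC(=C)OCC | intermediate
25 | ethyl 2-[(1R)-2,6,6-trimethylcyclohex-2-en-1-yl]acetate | CC1=CCCC(C)(C)[C@H]1CC(=O)OCC | intermediate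
26 | ethyl 2-[(1R)-2,6,6-trimethyl-4-oxocyclohex-2-en-1-yl]acetate | CC1=CC(=O)CC(C)(C)[C@H]1CC(=O)OCC | intermediate
27 | ethyl 2-[(1R,4R)-4-hydroxy-2,6,6-trimethylcyclohex-2-en-1-yl]acetate | CC1=C[C@H](O)CC(C)(C)[C@H]1CC(=O)OCC | intermediate
28 | ethyl 2-{(1R,4R)-4-[(tert-butyldimethylsilyl)oxy]-2,6,6-trimethylcyclohex-2-en-1-yl}acetate | CC1=C[C@H](O[Si](C)(C)C(C)(C)C)CC(C)(C)[C@H]1CC(=O)OCC | intermediate
29 | 2-{(1R,4R)-4-[(tert-butyldimethylsilyl)oxy]-2,6,6-trimethylcyclohex-2-en-1-yl}ethan-1-ol | CC1=C[C@H](O[Si](C)(C)C(C)(C)C)CC(C)(C)[C@H]1CCO | intermediate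
30 | {[(1R,4R)-4-(2-bromoethyl)-3,5,5-trimethylcyclohex-2-en-1-yl]oxy}(tert-butyl)dimethylsilane | CC1=C[C@H](O[Si](C)(C)C(C)(C)C)CC(C)(C)[C@H]1CCBr | intermediate
31 | prop-2-yn-1-ol | C#CCO | starting material
32 | Grignard reagent from 30 | CC1=C[C@H](O[Si](C)(C)C(C)(C)C)CC(C)(C)[C@H]1CC[Mg]Br | intermediate
33 | bromomagnesium prop-2-yn-1-olate | C#CCO[Mg]Br | intermediate
34 | (Z)-alkenylmagnesium chelate | CC1=C[C@H](O[Si](C)(C)C(C)(C)C)CC(C)(C)[C@H]1CC/C(CO[Mg]Br)=C/[Mg]Br | intermediate
35 | (2Z)-2-(2-{(1R,4R)-4-[(tert-butyldimethylsilyl)oxy]-2,6,6-trimethylcyclohex-2-en-1-yl}ethyl)-3-iodoprop-2-en-1-ol | CC1=C[C@H](O[Si](C)(C)C(C)(C)C)CC(C)(C)[C@H]1CC/C(CO)=C/I | intermediate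
36 | (2Z)-iodoenal corresponding to 35 | CC1=C[C@H](O[Si](C)(C)C(C)(C)C)CC(C)(C)[C@H]1CC/C(C=O)=C/I | intermediate
37 | (2Z)-2-(2-{(1R,4R)-4-[(tert-butyldimethylsilyl)oxy]-2,6,6-trimethylcyclohex-2-en-1-yl}ethyl)-3-iodoprop-2-enoic acid | CC1=C[C@H](O[Si](C)(C)C(C)(C)C)CC(C)(C)[C@H]1CC/C(C(=O)O)=C/I | intermediate
38 | (E)-3-methylpent-2-en-4-yn-1-ol | C#C/C(C)=C/CO | starting material
39 | (2Z,6E)-enynoic acid (Sonogashira product) | CC1=C[C@H](O[Si](C)(C)C(C)(C)C)CC(C)(C)[C@H]1CC/C(C(=O)O)=C/C#C/C(C)=C/CO | intermediate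
40 | (5Z)-3-(2-{(1R,4R)-4-[(tert-butyldimethylsilyl)oxy]-2,6,6-trimethylcyclohex-2-en-1-yl}ethyl)-5-[(2E)-4-hydroxy-2-methylbut-2-en-1-ylidene]furan-2(5H)-one | CC1=C[C@H](O[Si](C)(C)C(C)(C)C)CC(C)(C)[C@H]1CCC1=C/C(=C/C(C)=C/CO)OC1=O | intermediate
41 | silyl-protected butenolide aldehyde | CC1=C[C@H](O[Si](C)(C)C(C)(C)C)CC(C)(C)[C@H]1CCC1=C/C(=C/C(C)=C/C=O)OC1=O | intermediate
42 | (2E)-4-[(2Z)-4-{2-[(1R,4R)-4-hydroxy-2,6,6-trimethylcyclohex-2-en-1-yl]ethyl}-5-oxofuran-2(5H)-ylidene]-3-methylbut-2-enal | CC1=C[C@H](O)CC(C)(C)[C@H]1CCC1=C/C(=C/C(C)=C/C=O)OC1=O | intermediate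
43 | [(3R)-3-hydroxyretinylidene]triphenylphosphorane | c1ccccc1P(c1ccccc1)(c1ccccc1)=C/C=C(C)/C=C/C=C(C)/C=C/C1=C(C)C[C@@H](O)CC1(C)C | intermediate
44 | 15Z isomer of the target | CC1=C[C@H](O)CC(C)(C)[C@H]1CCC1=C/C(=C/C(C)=C/C=C\C=C(C)\C=C\C=C(C)\C=C\C2=C(C)C[C@@H](O)CC2(C)C)OC1=O | intermediate
45 | CNP0242041.1, (3R,3'R,6'R)-3,3'-dihydroxy-7',8'-dihydro-β,ε-caroten-19',11'-olide | CC1=C[C@H](O)CC(C)(C)[C@H]1CCC1=C/C(=C/C(C)=C/C=C/C=C(C)/C=C/C=C(C)/C=C/C2=C(C)C[C@@H](O)CC2(C)C)OC1=O | target

Total step count: 25. Longest linear sequence: 14 steps (steps 12–24, then step 25); the β-ring branch runs through steps 1–6 and 8–11 into step 25, with step 7 as a one-step side branch.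

Steps most likely to fail

Step 2. The zwitterion formed after the first C–C bond may close at the silyloxy-bearing carbon to a cyclobutene, the diene may be protodesilylated by the Lewis acid, or the double bond may slip into conjugation with the ketone during hydrolysis. The fallback sets out from 1 and comes back at 5, forming the same two ring bonds by Michael addition and aldol condensation instead of cycloaddition. Mesityl oxide 1 is condensed with ethyl acetoacetate (ZnCl2, PhMe, reflux, removal of water) to racemic ethyl 2,6,6-trimethyl-4-oxocyclohex-2-ene-1-carboxylate F1. The enone is then deconjugated by forming the extended dienolate (LiN(i-Pr)2, THF, −78 °C) and protonating it kinetically at the α-carbon (AcOH, −78 °C), which should give 5.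

Step 3. Enantioface discrimination of a ketone flanked by two methylene groups may be insufficient with the enzymes available, or the double bond may migrate during a slow reduction. The fallback sets out from 5 and comes back at 6 by resolution instead of asymmetric reduction. NaBH4 (MeOH, 0 °C) gives racemic ethyl 4-hydroxy-2,6,6-trimethylcyclohex-1-ene-1-carboxylate F2. Lipase-catalysed acylation (Burkholderia cepacia lipase, vinyl acetate, t-BuOMe, 30 °C) is expected to convert the R enantiomer into ethyl (4R)-4-acetoxy-2,6,6-trimethylcyclohex-1-ene-1-carboxylate F3, which is separated from the unreacted S alcohol. Ethanolysis (K2CO3, EtOH, 25 °C) then gives 6.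

Step 25. The unprotected hydroxyl groups may quench part of the ylide, the enol lactone may open under basic conditions, and equilibration of the 15Z isomer may be incomplete or may scramble other double bonds. The fallback sets out from 17 and 41 and comes back at 45, replacing the Wittig reaction by a Julia–Kocienski olefination of fully protected partners. Mitsunobu reaction of 17 with 1-phenyl-1H-tetrazole-5-thiol (PPh3, diisopropyl azodicarboxylate, THF, 0 °C) gives (3R)-3-[(tert-butyldimethylsilyl)oxy]retinyl 1-phenyltetrazol-5-yl sulfide F4. Oxidation (H2O2, (NH4)6Mo7O24, EtOH, 0 °C) gives the corresponding sulfone F5. Its potassium salt (KN(SiMe3)2, THF, −78 °C) is combined with aldehyde 41 and the product equilibrated as in step 25 to the bis(tert-butyldimethylsilyl) ether of the target F6. Buffered desilylation (Bu4NF, AcOH, THF) then gives 45.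

Further compounds
F1 | step 2 | ethyl 2,6,6-trimethyl-4-oxocyclohex-2-ene-1-carboxylate (racemic) | CCOC(=O)C1C(C)=CC(=O)CC1(C)C
F2 | step 3 | ethyl 4-hydroxy-2,6,6-trimethylcyclohex-1-ene-1-carboxylate (racemic) | CCOC(=O)C1=C(C)CC(O)CC1(C)C
F3 | step 3 | ethyl (4R)-4-acetoxy-2,6,6-trimethylcyclohex-1-ene-1-carboxylate | CCOC(=O)C1=C(C)C[C@@H](OC(C)=O)CC1(C)C
F4 | step 25 | (3R)-3-[(tert-butyldimethylsilyl)oxy]retinyl 1-phenyl-1H-tetrazol-5-yl sulfide | c1ccccc1-n1nnnc1SC/C=C(C)/C=C/C=C(C)/C=C/C1=C(C)C[C@@H](O[Si](C)(C)C(C)(C)C)CC1(C)C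
F5 | step 25 | (3R)-3-[(tert-butyldimethylsilyl)oxy]retinyl 1-phenyl-1H-tetrazol-5-yl sulfone | c1ccccc1-n1nnnc1S(=O)(=O)C/C=C(C)/C=C/C=C(C)/C=C/C1=C(C)C[C@@H](O[Si](C)(C)C(C)(C)C)CC1(C)C
F6 | step 25 | 3,3'-bis(tert-butyldimethylsilyl) ether of the target | CC1=C[C@H](O[Si](C)(C)C(C)(C)C)CC(C)(C)[C@H]1CCC1=C/C(=C/C(C)=C/C=C/C=C(C)/C=C/C=C(C)/C=C/C2=C(C)C[C@@H](O[Si](C)(C)C(C)(C)C)CC2(C)C)OC1=O
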